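**Retrosynthetic overview**

1. Feature: the carbinolamine carbon (C–OH, bonded to guanidine N3, to the triamino carbon and to the first CH2 of the piperidine ring) is a masked acylguanidine carbonyl. Cutting its bond to that CH2 opens the piperidine and leaves a spiro aminal whose spiro atom, the triamino carbon, is shared by a glycocyamidine ring and the pyrrolo[1,2-c]imidazol-1-one ring, with a 3-halopropyl chain on the lactam nitrogen.
2. Forward, this C–C bond and the piperidine ring are made last, by a SmI2 Barbier closure of the 3-iodopropyl chain onto the ring carbonyl. Three Boc groups first make that carbonyl imide-like and remove every N–H (which would quench the carbanion); TFA then unmasks the target.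
3. The spiro triamino carbon is the aminal carbon of a glyoxylate-derived pyrroloimidazolone ester: radical bromination, then cyclocondensation with N-Boc-guanidine builds the glycocyamidine ring. It forms racemic, and the (S) antipode is taken by chiral chromatography once the centre is configurationally locked.
4. Ring order: pyrrole (bought) → imidazolone ring (aminal condensation of the N-(3-chloropropyl) amide with ethyl glyoxylate) → glycocyamidine ring (spiro) → piperidine ring (key step).

Key step: step 7

Assumption: exhaustive Boc acylation of 8 is taken to put two Boc groups on the exocyclic nitrogen and one on the acyl ring nitrogen N3, with N1 beside the quaternary spiro carbon left as the imine nitrogen; a different tri-Boc regioisomer would also carry no N–H and would be taken through the same steps.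

**Route**

Step 1
Reactants: 1 2,2,2-trichloro-1-(4,5-dibromo-1H-pyrrol-2-yl)ethan-1-one; 2 3-chloropropan-1-amine hydrochloride
Product: 3 4,5-dibromo-N-(3-chloropropyl)-1H-pyrrole-2-carboxamide
Conditions: Et3N (2.2 equiv), MeCN, rt
Reagents that add atoms: none
Why: Haloform-type acyl substitution, in which the amine adds to the trichloromethyl ketone and expels the trichloromethyl anion as chloroform, the standard way to make bromopyrrole carboxamides without touching the pyrrole N–H.

Step 2
Reactants: 3 4,5-dibromo-N-(3-chloropropyl)-1H-pyrrole-2-carboxamide; 4 ethyl glyoxylate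
Product: 5 racemic ethyl 5,6-dibromo-2-(3-chloropropyl)-1-oxo-2,3-dihydro-1H-pyrrolo[1,2-c]imidazole-3-carboxylate
Conditions: 4 (50% in toluene, 1.5 equiv), TsOH·H2O (10 mol %), 4 Å MS, toluene, 80 °C
Reagents that add atoms: none
Why: Acid-catalysed N,N-acetal (aminal) condensation, in which the amide N–H and the aldehyde give the N-acyl hemiaminal, ionisation gives the N-acyliminium ion and the pyrrole nitrogen closes the five-membered imidazolone ring, C-attack being shut off because C4 and C5 carry bromine and C3 is deactivated by the acyl group; the new stereocentre forms racemic and is erased in step 3.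

Step 3
Reactants: 5 racemic aminal ester; 6 N-Boc-guanidine
Product: 8 racemic mono-Boc spiro aminal chloride, via tertiary bromo ester 7 (not isolated)
Conditions: NBS (1.0 equiv), AIBN (5 mol %), PhCF3, 80 °C; then 0 °C, 6 (1.5 equiv), iPr2NEt (2 equiv), MeCN, 0 °C to rt
Reagents that add atoms: N-bromosuccinimide, O=C1CCC(=O)N1Br
Why: Wohl–Ziegler radical bromination of the captodative C3–H (flanked by two nitrogens and the ester, as in the α-bromination of N-acylglycine esters) gives the tertiary bromide, and guanidine cyclocondensation with this α-bromo ester then builds the 2-aminoimidazol-4-one ring, one free NH2 displacing bromide through the nitrogen-stabilised cation and the other acylating with the ester (5-exo-trig); the spiro triamino carbon forms racemic.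

Step 4
Reactants: 8 racemic mono-Boc spiro aminal chloride
Product: 9 racemic tri-Boc spiro chloride
Conditions: Boc2O (4 equiv), DMAP (0.2 equiv), Et3N (3 equiv), CH2Cl2, 0 °C to rt
Reagents that add atoms: di-tert-butyl dicarbonate, CC(C)(C)OC(=O)OC(=O)OC(C)(C)C
Why: DMAP-catalysed N-acylation with Boc2O, which cyclic 2-aminoazole-type guanidines accept three times (ring nitrogen once, exocyclic nitrogen twice), so that no N–H remains, the hindered N1 stays the imine nitrogen and the ring carbonyl becomes imide-like.

Step 5
Reactants: 9 racemic tri-Boc spiro chloride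
Product: 10 (S)-tri-Boc spiro chloride
Conditions: preparative SFC, immobilised amylose tris(3,5-dimethylphenylcarbamate) column, CO2/iPrOH, 35 °C
Reagents that add atoms: none
Why: Resolution by chromatography on a polysaccharide chiral stationary phase, placed here because without an N–H on N1 the spiro aminal can no longer open and re-close and is therefore configurationally fixed; the (S) antipode is to be identified by anomalous-dispersion X-ray diffraction using the bromine atoms.

Step 6
Reactants: 10 (S)-tri-Boc spiro chloride
Product: 11 (S)-tri-Boc spiro iodide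
Conditions: NaI (10 equiv), acetone, reflux, dark
Reagents that add atoms: sodium iodide, [Na+].[I-]
Why: Finkelstein exchange, an SN2 displacement of the primary chloride by iodide driven by precipitation of NaCl from acetone, under neutral conditions that leave the Boc groups and the spiro centre alone.

Step 7
Reactants: 11 (S)-tri-Boc spiro iodide
Product: 12 tri-Boc cis-fused carbinolamine
Conditions: SmI2 (2.5 equiv, 0.1 M in THF), Fe(dbm)3 (tris(dibenzoylmethanato)iron, 3 mol %), THF, −40 to 0 °C; pH 7 phosphate buffer
Reagents that add atoms: none
Why: Proposed new method: SmI2, helped by the trivalent-iron precatalyst, reduces the primary C–I bond of 11 through the alkyl radical to an alkylsamarium, which adds to the C4 carbonyl of the glycocyamidine ring, an imide-type carbonyl because N3 carries a Boc group, and the trivalent samarium alkoxide is protonated on work-up. The closest known reaction is the SmI2 Barbier cyclisation of N-(ω-iodoalkyl) imides to bicyclic hydroxy lactams; an N-Boc acylguanidine carbonyl has not served as the acceptor. The piperidine ring closes 6-exo-trig (terminal CH2, two CH2, lactam nitrogen, spiro carbon, C4). The new carbinolamine centre is controlled by the spiro carbon: the chain hangs from the lactam nitrogen on one face of the planar five-membered ring, so the C–C bond forms on that face and the oxygen ends cis to the pyrrole nitrogen, the only geometry the 5/6 fusion allows. The step needs C–I reduction in preference to the two pyrrole C–Br bonds (secured by leaving out HMPA and staying at or below 0 °C), attack at C4 and not at the pyrrole lactam carbonyl in a 5-exo mode (secured by Boc activation of C4 against a deactivated vinylogous amide), and a carbanion that is not quenched (secured by the absence of any N–H in 11).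

Step 8
Reactants: 12 tri-Boc cis-fused carbinolamine
Product: 13 target, carbinolamine carbon (R), triamino carbon (S)
Conditions: TFA/CH2Cl2 (1:3), 0 °C to rt; aq NaHCO3 work-up
Reagents that add atoms: none
Why: Acidolysis of the three tert-butyl carbamates with loss of 2-methylpropene and CO2, in a cis-fused cage where any reversible ionisation, ring–chain tautomer or Boc shift carried over from step 7 can only return the same stereoisomer.

**Compound list**

1 | 2,2,2-trichloro-1-(4,5-dibromo-1H-pyrrol-2-yl)ethan-1-one | O=C(c1cc(Br)c(Br)[nH]1)C(Cl)(Cl)Cl | starting material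
2 | 3-chloropropan-1-amine hydrochloride | NCCCCl.Cl | starting material
3 | 4,5-dibromo-N-(3-chloropropyl)-1H-pyrrole-2-carboxamide | O=C(NCCCCl)c1cc(Br)c(Br)[nH]1 | intermediate
4 | ethyl glyoxylate (ethyl 2-oxoacetate) | CCOC(=O)C=O | starting material
5 | ethyl 5,6-dibromo-2-(3-chloropropyl)-1-oxo-2,3-dihydro-1H-pyrrolo[1,2-c]imidazole-3-carboxylate, racemic | CCOC(=O)C1N(CCCCl)C(=O)c2cc(Br)c(Br)n12 | intermediate
6 | N-Boc-guanidine (tert-butyl carbamimidoylcarbamate) | CC(C)(C)OC(=O)N=C(N)N | starting material
7 | ethyl 3,5,6-tribromo-2-(3-chloropropyl)-1-oxo-2,3-dihydro-1H-pyrrolo[1,2-c]imidazole-3-carboxylate, racemic, not isolated | CCOC(=O)C1(Br)N(CCCCl)C(=O)c2cc(Br)c(Br)n12 | intermediate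
8 | racemic mono-Boc spiro aminal chloride: C3 of 5,6-dibromo-2-(3-chloropropyl)-2,3-dihydro-1H-pyrrolo[1,2-c]imidazol-1-one is also C5 of 2-(Boc-amino)-1,5-dihydro-4H-imidazol-4-one | CC(C)(C)OC(=O)NC1=NC(=O)C2(N1)N(CCCCl)C(=O)c1cc(Br)c(Br)n12 | intermediate
9 | racemic tri-Boc spiro chloride: as 8, with N(Boc)2 on the exocyclic nitrogen, Boc on the acyl ring nitrogen N3 and a C2=N1 double bond | CC(C)(C)OC(=O)N(C(=O)OC(C)(C)C)C1=NC2(N(CCCCl)C(=O)c3cc(Br)c(Br)n23)C(=O)N1C(=O)OC(C)(C)C | intermediate
10 | (S)-tri-Boc spiro chloride, (S) at the spiro triamino carbon | CC(C)(C)OC(=O)N(C(=O)OC(C)(C)C)C1=N[C@]2(N(CCCCl)C(=O)c3cc(Br)c(Br)n23)C(=O)N1C(=O)OC(C)(C)C | intermediate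
11 | (S)-tri-Boc spiro iodide: 10 with 3-iodopropyl on the lactam nitrogen | CC(C)(C)OC(=O)N(C(=O)OC(C)(C)C)C1=N[C@]2(N(CCCI)C(=O)c3cc(Br)c(Br)n23)C(=O)N1C(=O)OC(C)(C)C | intermediate
12 | tri-Boc cis-fused carbinolamine: target skeleton with N(Boc)2 on the exocyclic nitrogen and Boc on the nitrogen bonded to the carbinolamine carbon; carbinolamine carbon (R), triamino carbon (S) | CC(C)(C)OC(=O)N(C(=O)OC(C)(C)C)C1=N[C@]23n4c(Br)c(Br)cc4C(=O)N2CCC[C@]3(O)N1C(=O)OC(C)(C)C | intermediate
13 | target CNP0143627.2: cis-fused tetracyclic dibromopyrrole guanidine carbinolamine; carbinolamine carbon (R), triamino carbon (S) | NC1=N[C@@]2(O)CCCN3C(=O)c4cc(Br)c(Br)n4[C@@]32N1 | target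

**Step count and risks**

Total step count: 8. Longest linear sequence: 8 (steps 1 to 8 from 1 or 2).

Steps most likely to fail:

Step 7 (Proposed new method). The alkylsamarium may be protonated or the C–I bond simply reduced before ring closure, the carbanion may add to the pyrrole lactam carbonyl, or the pyrrole C–Br bonds may be reduced. Fallback by known chemistry, setting out from 11 and returning at 13: the iodide of 11 is displaced with PhSO2Na in DMF at rt to give the (S)-tri-Boc spiro phenyl sulfone F1. LiN(SiMe3)2 (2 equiv) in THF at −78 °C forms the α-sulfonyl carbanion, which is acylated intramolecularly by the Boc-activated C4 carbonyl (acylation of a sulfone anion by an N-acyl carbamate); this opens the glycocyamidine ring and gives the ring-opened β-keto sulfone F2. SmI2 in THF/MeOH at −78 °C removes the sulfonyl group (reductive desulfonylation of a β-keto sulfone) to give the tri-Boc-guanidino piperidin-3-one F3. TFA in CH2Cl2 then strips the Boc groups, and the free guanidine closes onto the ketone from the only accessible face to give 13.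

Step 3. Hydrogen abstraction may be unselective (N–CH2 positions), or the tertiary cation may be captured by succinimide or moisture before the guanidine arrives. Fallback, setting out from 3 and returning at 8: commercial glycocyamidine is acylated with Boc2O to tert-butyl (4-oxo-4,5-dihydro-1H-imidazol-2-yl)carbamate F4, and C5 is dibrominated with NBS in MeCN at 0 °C to give the 5,5-dibromide F5. F5 is added to amide 3 and Cs2CO3 in DMF at 0 °C; the pyrrole nitrogen and then the amide nitrogen replace the two bromides by elimination–addition through the acylimine (as in the amination of 5-halohydantoins), which gives 8 directly.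

Step 2. Ring closure may stall at the open N-acyl hemiaminal because the brominated pyrrole nitrogen is a weak nucleophile, or the acid may cause bromine migration on the pyrrole. Fallback, setting out from 3 and returning at 5: base-mediated double N-alkylation with ethyl dibromoacetate (K2CO3, DMF, rt). The pyrrolide nitrogen displaces one bromide to give ethyl 2-bromo-2-{2,3-dibromo-5-[(3-chloropropyl)carbamoyl]-1H-pyrrol-1-yl}acetate F6, whose amide nitrogen then closes the ring by 5-exo-tet displacement to give 5.

Further compounds
F1 | step 7 | (S)-tri-Boc spiro phenyl sulfone: 11 with 3-(phenylsulfonyl)propyl on the lactam nitrogen | CC(C)(C)OC(=O)N(C(=O)OC(C)(C)C)C1=N[C@]2(N(CCCS(=O)(=O)c4ccccc4)C(=O)c3cc(Br)c(Br)n23)C(=O)N1C(=O)OC(C)(C)C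
F2 | step 7 | ring-opened β-keto sulfone: (S)-aminal carbon bearing the tri-Boc-guanidine nitrogen, in a 3-oxo-4-(phenylsulfonyl)piperidine fused to the dibromopyrroloimidazolone, sulfonyl carbon as a mixture | CC(C)(C)OC(=O)NC(=N[C@@]12C(=O)C(S(=O)(=O)c3ccccc3)CCN1C(=O)c1cc(Br)c(Br)n12)N(C(=O)OC(C)(C)C)C(=O)OC(C)(C)C
F3 | step 7 | tri-Boc-guanidino piperidin-3-one: F2 without the phenylsulfonyl group | CC(C)(C)OC(=O)NC(=N[C@@]12C(=O)CCCN1C(=O)c1cc(Br)c(Br)n12)N(C(=O)OC(C)(C)C)C(=O)OC(C)(C)C
F4 | step 3 | tert-butyl (4-oxo-4,5-dihydro-1H-imidazol-2-yl)carbamate | CC(C)(C)OC(=O)NC1=NC(=O)CN1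
F5 | step 3 | tert-butyl (5,5-dibromo-4-oxo-4,5-dihydro-1H-imidazol-2-yl)carbamate | CC(C)(C)OC(=O)NC1=NC(=O)C(Br)(Br)N1
F6 | step 2 | ethyl 2-bromo-2-{2,3-dibromo-5-[(3-chloropropyl)carbamoyl]-1H-pyrrol-1-yl}acetate | CCOC(=O)C(Br)n1c(Br)c(Br)cc1C(=O)NCCCCl
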